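**Strategy.** The chain is numbered from the furyl CH2 (C1) to the lactone carbonyl (C15). Everything rests on cutting the E C7=C8 olefin, whose C8 methyl lies cis to the oxygen-bearing C6: the C6 oxygen, the methyl carbon, C8, C7 and C6 fit a temporary five-membered butenolide (ring C; ring A is the furan, ring B the final γ-lactone). Ring-closing metathesis of an ester joining the west (S)-vinyl carbinol (C1–C7) to a 2-methylidene acid (C8–C11, C11 as a dioxolane) forges C7=C8 and fixes its geometry in one operation; reduction then turns the ring carbonyl into the C8 methyl. Ring B follows by reagent-controlled epoxidation and epoxy acid lactonisation.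

Key step: step 10

Remark: in this numbering the target is (6S,11R,12S); ylides 24 and 28, phosphonate 12, D-(−)-diisopropyl tartrate and 2-nitrobenzenesulfonylhydrazide are taken as purchased reagents.

Step 1
Reactants: 1 acrolein; 2 propargyl bromide
Product: 4 rac-hex-1-en-5-yn-3-ol, via allenylzinc bromide 3 (not isolated)
Conditions: Zn dust, THF, 0 °C; then 1, −20 °C to rt; aq. NH4Cl
Reagents that add atoms: none
Why: Barbier propargylation, in which zinc inserts into 2 and the resulting allenylzinc bromide adds through its γ-carbon to the carbonyl carbon of acrolein (1,2-addition) to give the homopropargylic vinyl carbinol as a racemate that is resolved in step 3.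

Step 2
Reactants: 4 rac-hex-1-en-5-yn-3-ol
Product: 6 rac-(5E)-6-iodo-5-methylhexa-1,5-dien-3-ol, via alkenylalane 5 (not isolated)
Conditions: Me3Al (3 equiv), Cp2ZrCl2 (0.25 equiv), CH2Cl2, 0 °C to rt; then I2, THF, −30 °C
Reagents that add atoms: trimethylaluminium, C[Al](C)C; iodine, II
Why: Negishi zirconium-catalysed carboalumination adds methyl and aluminium syn across the terminal alkyne (methyl to the internal carbon) while the hydroxyl rides as its aluminium alkoxide and the vinyl group stays untouched, and iodinolysis of the alkenyl–aluminium bond with retention should give the E vinyl iodide.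

Step 3
Reactants: 6 rac-(5E)-6-iodo-5-methylhexa-1,5-dien-3-ol
Product: 7 (3S,5E)-6-iodo-5-methylhexa-1,5-dien-3-ol
Conditions: Ti(Oi-Pr)4 (0.15 equiv), D-(−)-diisopropyl tartrate (0.2 equiv), t-BuOOH (0.65 equiv), 4 Å molecular sieves, CH2Cl2, −20 °C, run past half conversion
Reagents that add atoms: none
Why: Sharpless kinetic resolution of a secondary allylic alcohol, in which the titanium–D-(−)-tartrate catalyst epoxidises the vinyl group of the (R)-alcohol much faster than that of the (S)-alcohol, so that the unreacted (S)-enantiomer, which carries the future C6 stereocentre, should be recovered and separated from the polar epoxy alcohol.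

Step 4
Reactants: 8 furan-3-carbaldehyde
Product: 9 3-ethenylfuran
Conditions: Ph3PCH3Br, KOt-Bu, Et2O, 0 °C to rt; distilled as an ethereal solution
Reagents that add atoms: methyltriphenylphosphonium bromide, C[P+](c1ccccc1)(c1ccccc1)c1ccccc1.[Br-]
Why: Wittig methylenation of an aromatic aldehyde with the non-stabilised ylide is reliable, and the volatile product is carried on in solution.

Step 5
Reactants: 9 3-ethenylfuran; 7 (3S,5E)-6-iodo-5-methylhexa-1,5-dien-3-ol
Product: 11 (3S,5E)-8-(furan-3-yl)-5-methylocta-1,5-dien-3-ol, via alkylborane 10 (not isolated)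
Conditions: 9 (1.5 equiv), 9-BBN-H (1.4 equiv), THF, 0 °C to rt; then 7, PdCl2(dppf) (5 mol%), AsPh3 (5 mol%), Cs2CO3, DMF/H2O, rt
Reagents that add atoms: none
Why: anti-Markovnikov hydroboration places boron on the terminal carbon of 9, and B-alkyl Suzuki–Miyaura coupling of the alkylborane with the vinyl iodide should proceed with retention of the E geometry and tolerate the free allylic alcohol, whose stereocentre is not involved, the slight excess of 9 leaving no B–H to attack the vinyl group of 7.

Step 6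
Reactants: 12 triethyl phosphonoacetate; 13 2-(2-bromoethyl)-1,3-dioxolane
Product: 14 ethyl 2-(diethoxyphosphoryl)-4-(1,3-dioxolan-2-yl)butanoate
Conditions: NaH, DMSO, rt; then 13, 60 °C
Reagents that add atoms: none
Why: SN2 C-alkylation of the sodium salt of the phosphonoacetate by the primary bromide, the acetal being inert to base.

Step 7
Reactants: 14 ethyl 2-(diethoxyphosphoryl)-4-(1,3-dioxolan-2-yl)butanoate
Product: 15 ethyl 4-(1,3-dioxolan-2-yl)-2-methylidenebutanoate
Conditions: aq. HCHO, K2CO3, H2O/THF, rt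
Reagents that add atoms: formaldehyde, C=O
Why: Horner–Wadsworth–Emmons olefination of formaldehyde by an α-alkyl phosphonoacetate under carbonate conditions is the standard entry to 2-alkyl acrylates.

Step 8
Reactants: 15 ethyl 4-(1,3-dioxolan-2-yl)-2-methylidenebutanoate
Product: 16 4-(1,3-dioxolan-2-yl)-2-methylidenebutanoic acid
Conditions: LiOH·H2O, THF/H2O, 0 °C to rt; then aq. HCl to pH 4, 0 °C
Reagents that add atoms: lithium hydroxide, [Li+].[OH-]
Why: saponification of the ethyl ester followed by cautious acidification, which keeps the dioxolane intact, frees the 2-methylidene acid.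

Step 9
Reactants: 11 (3S,5E)-8-(furan-3-yl)-5-methylocta-1,5-dien-3-ol; 16 4-(1,3-dioxolan-2-yl)-2-methylidenebutanoic acid
Product: 17 (3S,5E)-8-(furan-3-yl)-5-methylocta-1,5-dien-3-yl 4-(1,3-dioxolan-2-yl)-2-methylidenebutanoate
Conditions: DCC, DMAP (0.1 equiv), CH2Cl2, 0 °C to rt
Reagents that add atoms: none
Why: Steglich esterification acylates the secondary allylic hydroxyl at oxygen, so the C6 configuration is retained and the two fragments are tethered through the future ring oxygen.

Step 10
Reactants: 17 (3S,5E)-8-(furan-3-yl)-5-methylocta-1,5-dien-3-yl 4-(1,3-dioxolan-2-yl)-2-methylidenebutanoate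
Product: 18 (5S)-3-[2-(1,3-dioxolan-2-yl)ethyl]-5-[(2E)-5-(furan-3-yl)-2-methylpent-2-enyl]furan-2(5H)-one
Conditions: (H2IMes)Cl2Ru=CH(2-i-PrO-C6H4) (second-generation Hoveyda–Grubbs catalyst, 10 mol% in two portions), 1,4-benzoquinone (10 mol%), toluene (0.005 M), 80 °C, argon sparge
Reagents that add atoms: none
Why: Ring-closing olefin metathesis, in which the ruthenium alkylidene first exchanges with the monosubstituted vinyl group at C7 and the resulting carbene adds in a [2+2] sense to the 1,1-disubstituted acrylate olefin, the metallacyclobutane collapsing to the C7=C8 bond with loss of ethene. The closest known reaction type is the metathesis of allylic esters of 2-substituted acrylic acids to α-substituted butenolides. The one new ring, the five-membered ring C (ring oxygen, carbonyl carbon, C8, C7, C6), is closed by intramolecular metathesis that leaves the new olefin endocyclic, so the acyl carbon and C6 are necessarily cis on C7=C8. No stereocentre is created, and the C6 centre secured in step 3 is not a reacting atom and should pass through unchanged. Only site selectivity is needed: the trisubstituted C3=C4 olefin could close only to a cyclobutene or to a tetrasubstituted olefin in a six-membered lactone, the furan is aromatic, and high dilution with removal of ethene should suppress intermolecular metathesis.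

Step 11
Reactants: 18 (5S)-3-[2-(1,3-dioxolan-2-yl)ethyl]-5-[(2E)-5-(furan-3-yl)-2-methylpent-2-enyl]furan-2(5H)-one
Product: 19 (2Z,4S,6E)-2-[2-(1,3-dioxolan-2-yl)ethyl]-9-(furan-3-yl)-6-methylnona-2,6-diene-1,4-diol
Conditions: i-Bu2AlH (4 equiv), CH2Cl2, −78 to 0 °C; aq. KNaC4H4O6
Reagents that add atoms: none
Why: exhaustive 1,2-reduction of the butenolide by i-Bu2AlH (lactone to lactol to hydroxy enal to allylic alcohol) frees the C6 hydroxyl and the C8 hydroxymethyl group without touching the olefin, so the Z geometry imposed by ring C is kept and the dioxolane should survive at low temperature.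

Step 12
Reactants: 19 (2Z,4S,6E)-2-[2-(1,3-dioxolan-2-yl)ethyl]-9-(furan-3-yl)-6-methylnona-2,6-diene-1,4-diol
Product: 21 (3E,5S,7E)-1-(1,3-dioxolan-2-yl)-10-(furan-3-yl)-3,7-dimethyldeca-3,7-dien-5-ol, via primary mesylate 20 (not isolated)
Conditions: MsCl (1.05 equiv), Et3N, THF, −40 °C; then LiBHEt3 (5 equiv), −78 to 0 °C
Reagents that add atoms: none
Why: low-temperature sulfonylation should select the unhindered primary allylic hydroxyl, and direct SN2 displacement of the mesylate by the powerful hydride donor LiBHEt3 turns the former ring carbonyl carbon into the C8 methyl without allylic transposition, the C6 hydroxyl being masked meanwhile as its weakly nucleophilic lithium alkoxytriethylborate.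

Step 13
Reactants: 21 (3E,5S,7E)-1-(1,3-dioxolan-2-yl)-10-(furan-3-yl)-3,7-dimethyldeca-3,7-dien-5-ol
Product: 22 (3E,5S,7E)-1-(1,3-dioxolan-2-yl)-10-(furan-3-yl)-3,7-dimethyldeca-3,7-dien-5-yl acetate
Conditions: Ac2O, pyridine, DMAP (cat.), CH2Cl2, 0 °C to rt
Reagents that add atoms: acetic anhydride, CC(=O)OC(C)=O
Why: DMAP-catalysed acetylation protects the C6 allylic alcohol as an ester that should survive the acidic, oxidative and ylide conditions ahead and is removed in the final saponification.

Step 14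
Reactants: 22 (3E,5S,7E)-1-(1,3-dioxolan-2-yl)-10-(furan-3-yl)-3,7-dimethyldeca-3,7-dien-5-yl acetate
Product: 23 (4E,6S,8E)-11-(furan-3-yl)-4,8-dimethyl-1-oxoundeca-4,8-dien-6-yl acetate
Conditions: PPTS (0.2 equiv), acetone/H2O, 55 °C
Reagents that add atoms: water, O
Why: mild pyridinium-acid-catalysed acetal hydrolysis unmasks the C11 aldehyde under buffered conditions that the allylic acetate, the 3-alkylfuran and the trisubstituted olefins should tolerate.

Step 15
Reactants: 23 (4E,6S,8E)-11-(furan-3-yl)-4,8-dimethyl-1-oxoundeca-4,8-dien-6-yl acetate; 24 2-(triphenylphosphoranylidene)propanal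
Product: 25 (2E,6E,8S,10E)-13-(furan-3-yl)-2,6,10-trimethyl-1-oxotrideca-2,6,10-trien-8-yl acetate
Conditions: 24 (1.5 equiv), toluene, 90 °C
Reagents that add atoms: none
Why: Wittig olefination with the stabilised formyl ylide should give the E 2-methyl enal and so adds C12, its methyl group and C13 with the C11=C12 geometry needed for the epoxidation.

Step 16
Reactants: 25 (2E,6E,8S,10E)-13-(furan-3-yl)-2,6,10-trimethyl-1-oxotrideca-2,6,10-trien-8-yl acetate
Product: 26 (2E,6E,8S,10E)-13-(furan-3-yl)-1-hydroxy-2,6,10-trimethyltrideca-2,6,10-trien-8-yl acetate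
Conditions: NaBH4, CeCl3·7H2O, MeOH, −40 °C
Reagents that add atoms: none
Why: Luche reduction delivers hydride 1,2 to the enal only and leaves the acetate and the olefins alone.

Step 17
Reactants: 26 (2E,6E,8S,10E)-13-(furan-3-yl)-1-hydroxy-2,6,10-trimethyltrideca-2,6,10-trien-8-yl acetate
Product: 27 (3E,5S,7E)-10-(furan-3-yl)-1-[(2R,3R)-3-(hydroxymethyl)-3-methyloxiran-2-yl]-3,7-dimethyldeca-3,7-dien-5-yl acetate
Conditions: Ti(Oi-Pr)4 (0.1 equiv), D-(−)-diisopropyl tartrate (0.13 equiv), t-BuOOH (2 equiv), 4 Å molecular sieves, CH2Cl2, −20 °C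
Reagents that add atoms: tert-butyl hydroperoxide, CC(C)(C)OO
Why: Sharpless asymmetric epoxidation, in which the titanium–D-(−)-tartrate–hydroperoxide complex binds the only free allylic alcohol and delivers oxygen to one face of the E C11=C12 olefin, sets C11 and C12 (both R in the epoxide) under reagent control whatever the remote C6 centre, while the other olefins, which lack a free allylic hydroxyl, and the furan should not be oxidised.

Step 18
Reactants: 27 (3E,5S,7E)-10-(furan-3-yl)-1-[(2R,3R)-3-(hydroxymethyl)-3-methyloxiran-2-yl]-3,7-dimethyldeca-3,7-dien-5-yl acetate; 28 methyl (triphenylphosphoranylidene)acetate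
Product: 30 methyl (2E)-3-[(2R,3R)-3-{(3E,5S,7E)-5-acetoxy-10-(furan-3-yl)-3,7-dimethyldeca-3,7-dienyl}-2-methyloxiran-2-yl]prop-2-enoate, via epoxy aldehyde 29 (not isolated)
Conditions: SO3·pyridine, DMSO, i-Pr2NEt, CH2Cl2, 0 °C; then 28 (2 equiv), 0 °C to rt
Reagents that add atoms: none
Why: Parikh–Doering oxidation gives an epoxy aldehyde that has no α-hydrogen and so cannot epimerise, and its capture in the same flask by the stabilised ylide in an E-selective Wittig reaction adds C14 and C15.

Step 19
Reactants: 30 methyl (2E)-3-[(2R,3R)-3-{(3E,5S,7E)-5-acetoxy-10-(furan-3-yl)-3,7-dimethyldeca-3,7-dienyl}-2-methyloxiran-2-yl]prop-2-enoate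
Product: 31 methyl 3-[(2R,3R)-3-{(3E,5S,7E)-5-acetoxy-10-(furan-3-yl)-3,7-dimethyldeca-3,7-dienyl}-2-methyloxiran-2-yl]propanoate
Conditions: 2-nitrobenzenesulfonylhydrazide (excess, in portions), Et3N, CH2Cl2, rt
Reagents that add atoms: none
Why: diimide reduction, in which diazene released from the sulfonylhydrazide transfers two hydrogens concertedly to the electron-poor disubstituted enoate olefin much faster than to the three trisubstituted olefins and, being metal-free and non-acidic, should spare the epoxide, the furan and the allylic acetate.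

Step 20
Reactants: 31 methyl 3-[(2R,3R)-3-{(3E,5S,7E)-5-acetoxy-10-(furan-3-yl)-3,7-dimethyldeca-3,7-dienyl}-2-methyloxiran-2-yl]propanoate
Product: 33 (5S)-5-[(1R,4E,6S,8E)-11-(furan-3-yl)-1,6-dihydroxy-4,8-dimethylundeca-4,8-dienyl]-5-methyloxolan-2-one, via epoxy acid 32 (not isolated)
Conditions: LiOH·H2O, THF/MeOH/H2O, 0 °C to rt; AcOH to pH 5; then camphorsulfonic acid (cat.), CH2Cl2, 0 °C
Reagents that add atoms: lithium hydroxide, [Li+].[OH-]
Why: saponification cleaves the methyl ester and the C6 acetate, and under mild acid catalysis the carboxyl group opens the epoxide 5-exo at the tertiary C12 with inversion (epoxy acid lactonisation), so the (11R,12R)-epoxide should give the (11R,12S)-hydroxy lactone of ring B with the epoxide oxygen kept as the C11 hydroxyl.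

**Compound list**

1 | acrolein | C=CC=O | starting material
2 | propargyl bromide | C#CCBr | starting material
3 | propa-1,2-dienylzinc bromide (allenylzinc bromide) | C=C=C[Zn]Br | intermediate
4 | rac-hex-1-en-5-yn-3-ol | C=CC(O)CC#C | intermediate
5 | [(1E)-4-(dimethylalumanyloxy)-2-methylhexa-1,5-dienyl]dimethylalumane (alkenylalane, racemic) | C=CC(O[Al](C)C)C/C(C)=C/[Al](C)C | intermediate
6 | rac-(5E)-6-iodo-5-methylhexa-1,5-dien-3-ol | C=CC(O)C/C(C)=C/I | intermediate
7 | (3S,5E)-6-iodo-5-methylhexa-1,5-dien-3-ol | C=C[C@@H](O)C/C(C)=C/I | intermediate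
8 | furan-3-carbaldehyde | O=Cc1ccoc1 | starting material
9 | 3-ethenylfuran | C=Cc1ccoc1 | intermediate
10 | 9-[2-(furan-3-yl)ethyl]-9-borabicyclo[3.3.1]nonane | C(Cc1ccoc1)B1C2CCCC1CCC2 | intermediate
11 | (3S,5E)-8-(furan-3-yl)-5-methylocta-1,5-dien-3-ol | C=C[C@@H](O)C/C(C)=C/CCc1ccoc1 | intermediate
12 | triethyl phosphonoacetate | CCOC(=O)CP(=O)(OCC)OCC | starting material
13 | 2-(2-bromoethyl)-1,3-dioxolane | BrCCC1OCCO1 | starting material
14 | ethyl 2-(diethoxyphosphoryl)-4-(1,3-dioxolan-2-yl)butanoate (racemic) | CCOC(=O)C(CCC1OCCO1)P(=O)(OCC)OCC | intermediate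
15 | ethyl 4-(1,3-dioxolan-2-yl)-2-methylidenebutanoate | C=C(CCC1OCCO1)C(=O)OCC | intermediate
16 | 4-(1,3-dioxolan-2-yl)-2-methylidenebutanoic acid | C=C(CCC1OCCO1)C(=O)O | intermediate
17 | (3S,5E)-8-(furan-3-yl)-5-methylocta-1,5-dien-3-yl 4-(1,3-dioxolan-2-yl)-2-methylidenebutanoate | C=C(CCC1OCCO1)C(=O)O[C@H](C=C)C/C(C)=C/CCc2ccoc2 | intermediate
18 | (5S)-3-[2-(1,3-dioxolan-2-yl)ethyl]-5-[(2E)-5-(furan-3-yl)-2-methylpent-2-enyl]furan-2(5H)-one | O=C1O[C@@H](C/C(C)=C/CCc2ccoc2)C=C1CCC3OCCO3 | intermediate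
19 | (2Z,4S,6E)-2-[2-(1,3-dioxolan-2-yl)ethyl]-9-(furan-3-yl)-6-methylnona-2,6-diene-1,4-diol | OC/C(CCC1OCCO1)=C\[C@@H](O)C/C(C)=C/CCc1ccoc1 | intermediate
20 | (2Z,4S,6E)-2-[2-(1,3-dioxolan-2-yl)ethyl]-9-(furan-3-yl)-4-hydroxy-6-methylnona-2,6-dienyl methanesulfonate | CS(=O)(=O)OC/C(CCC1OCCO1)=C\[C@@H](O)C/C(C)=C/CCc1ccoc1 | intermediate
21 | (3E,5S,7E)-1-(1,3-dioxolan-2-yl)-10-(furan-3-yl)-3,7-dimethyldeca-3,7-dien-5-ol | C/C(CCC1OCCO1)=C\[C@@H](O)C/C(C)=C/CCc1ccoc1 | intermediate
22 | (3E,5S,7E)-1-(1,3-dioxolan-2-yl)-10-(furan-3-yl)-3,7-dimethyldeca-3,7-dien-5-yl acetate | C/C(CCC1OCCO1)=C\[C@@H](OC(C)=O)C/C(C)=C/CCc1ccoc1 | intermediate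
23 | (4E,6S,8E)-11-(furan-3-yl)-4,8-dimethyl-1-oxoundeca-4,8-dien-6-yl acetate | C/C(CCC=O)=C\[C@@H](OC(C)=O)C/C(C)=C/CCc1ccoc1 | intermediate
24 | 2-(triphenylphosphoranylidene)propanal | CC(C=O)=P(c1ccccc1)(c1ccccc1)c1ccccc1 | starting material
25 | (2E,6E,8S,10E)-13-(furan-3-yl)-2,6,10-trimethyl-1-oxotrideca-2,6,10-trien-8-yl acetate | O=C/C(C)=C/CC/C(C)=C/[C@@H](OC(C)=O)C/C(C)=C/CCc1ccoc1 | intermediate
26 | (2E,6E,8S,10E)-13-(furan-3-yl)-1-hydroxy-2,6,10-trimethyltrideca-2,6,10-trien-8-yl acetate | OC/C(C)=C/CC/C(C)=C/[C@@H](OC(C)=O)C/C(C)=C/CCc1ccoc1 | intermediate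
27 | (3E,5S,7E)-10-(furan-3-yl)-1-[(2R,3R)-3-(hydroxymethyl)-3-methyloxiran-2-yl]-3,7-dimethyldeca-3,7-dien-5-yl acetate | OC[C@@]1(C)O[C@@H]1CC/C(C)=C/[C@@H](OC(C)=O)C/C(C)=C/CCc1ccoc1 | intermediate
28 | methyl (triphenylphosphoranylidene)acetate | COC(=O)C=P(c1ccccc1)(c1ccccc1)c1ccccc1 | starting material
29 | (3E,5S,7E)-1-[(2R,3S)-3-formyl-3-methyloxiran-2-yl]-10-(furan-3-yl)-3,7-dimethyldeca-3,7-dien-5-yl acetate | O=C[C@@]1(C)O[C@@H]1CC/C(C)=C/[C@@H](OC(C)=O)C/C(C)=C/CCc1ccoc1 | intermediate
30 | methyl (2E)-3-[(2R,3R)-3-{(3E,5S,7E)-5-acetoxy-10-(furan-3-yl)-3,7-dimethyldeca-3,7-dienyl}-2-methyloxiran-2-yl]prop-2-enoate | COC(=O)/C=C/[C@@]1(C)O[C@@H]1CC/C(C)=C/[C@@H](OC(C)=O)C/C(C)=C/CCc1ccoc1 | intermediate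
31 | methyl 3-[(2R,3R)-3-{(3E,5S,7E)-5-acetoxy-10-(furan-3-yl)-3,7-dimethyldeca-3,7-dienyl}-2-methyloxiran-2-yl]propanoate | COC(=O)CC[C@@]1(C)O[C@@H]1CC/C(C)=C/[C@@H](OC(C)=O)C/C(C)=C/CCc1ccoc1 | intermediate
32 | 3-[(2R,3R)-3-{(3E,5S,7E)-10-(furan-3-yl)-5-hydroxy-3,7-dimethyldeca-3,7-dienyl}-2-methyloxiran-2-yl]propanoic acid | OC(=O)CC[C@@]1(C)O[C@@H]1CC/C(C)=C/[C@@H](O)C/C(C)=C/CCc1ccoc1 | intermediate
33 | (5S)-5-[(1R,4E,6S,8E)-11-(furan-3-yl)-1,6-dihydroxy-4,8-dimethylundeca-4,8-dienyl]-5-methyloxolan-2-one | C/C(=C\[C@@H](O)C/C(C)=C/CCc1ccoc1)CC[C@@H](O)[C@]1(C)CCC(=O)O1 | target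

**Count and risk**

Total steps: 20. Longest linear sequence: 16 (steps 1–3, 5, 9–20).

The three steps most likely to fail, in falling order of risk:

Step 12. The free C6 hydroxyl, held cis to the activated primary allylic carbon, may close onto it to a 2,5-dihydrofuran, the sulfonylation may fail to distinguish the two hydroxyls, or hydride may attack with allylic transposition. The fallback sets out from diol 19 and removes the free hydroxyl from the neighbourhood of the leaving group. Double silylation (TBSCl, imidazole, DMF) would give the bis(tert-butyldimethylsilyl) ether F6. Selective cleavage of the primary allylic silyl ether (HF·pyridine, pyridine, THF, 0 °C) would give the primary alcohol F7. Mesylation (MsCl, Et3N, THF, −40 °C) would give the mesylate F8, and LiBHEt3 would give the silyl ether F9. Bu4NF in THF would then come back to the route at alcohol 21.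

Step 10. Closure onto the hindered, electron-poor 1,1-disubstituted olefin may be outrun by intermolecular metathesis at the vinyl group or by catalyst decay with olefin migration. The fallback builds ring C by carbonyl olefination and lactonisation instead of metathesis and sets out from iodo alcohol 7. Silylation (TBSCl, imidazole) would give the silyl ether F1. Lemieux–Johnson cleavage of its terminal vinyl group (OsO4 cat., NaIO4, 2,6-lutidine, dioxane/H2O; the iodo-olefin is electron-poor and slower) would give the α-silyloxy aldehyde F2. Still–Gennari olefination with the trifluoroethyl phosphonate F3 (made from methyl bis(2,2,2-trifluoroethyl)phosphonoacetate and 13 as in step 6; KN(SiMe3)2, 18-crown-6, THF, −78 °C) would give the Z enoate F4. Desilylation with HF·pyridine would free the C6 hydroxyl, which lactonises onto the cis ester to the iodo butenolide F5. B-alkyl Suzuki–Miyaura coupling of F5 with borane 10 under the conditions of step 5 would come back to the route at butenolide 18.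

Step 19. Hydrogen transfer to the enoate next to the fully substituted epoxide carbon may be sluggish, and forcing it may begin to saturate the trisubstituted olefins. The fallback sets out from epoxy alcohol 27 and brings in C14–C15 at the sp3 level, so that no C13=C14 olefin is ever made and steps 18 and 19 are both bypassed. Tf2O and 2,6-lutidine in CH2Cl2 at −78 °C would give the epoxy triflate F10. SN2 displacement with the lithium enolate of methyl acetate (LiN(i-Pr)2, THF, −78 °C) would come back to the route at ester 31.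

**Further compounds**

F1 | step 10 | tert-butyl{[(3S,5E)-6-iodo-5-methylhexa-1,5-dien-3-yl]oxy}dimethylsilane | C=C[C@@H](O[Si](C)(C)C(C)(C)C)C/C(C)=C/I
F2 | step 10 | (2S,4E)-2-[tert-butyl(dimethyl)silyloxy]-5-iodo-4-methylpent-4-enal | O=C[C@@H](O[Si](C)(C)C(C)(C)C)C/C(C)=C/I
F3 | step 10 | methyl 2-[bis(2,2,2-trifluoroethoxy)phosphoryl]-4-(1,3-dioxolan-2-yl)butanoate | COC(=O)C(CCC1OCCO1)P(=O)(OCC(F)(F)F)OCC(F)(F)F
F4 | step 10 | methyl (2Z,4S,6E)-4-[tert-butyl(dimethyl)silyloxy]-2-[2-(1,3-dioxolan-2-yl)ethyl]-7-iodo-6-methylhepta-2,6-dienoate | COC(=O)/C(CCC1OCCO1)=C\[C@@H](O[Si](C)(C)C(C)(C)C)C/C(C)=C/I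
F5 | step 10 | (5S)-3-[2-(1,3-dioxolan-2-yl)ethyl]-5-[(2E)-3-iodo-2-methylprop-2-enyl]furan-2(5H)-one | O=C1O[C@@H](C/C(C)=C/I)C=C1CCC2OCCO2
F6 | step 12 | 1,4-bis-O-(tert-butyldimethylsilyl) ether of diol 19 | CC(C)(C)[Si](C)(C)OC/C(CCC1OCCO1)=C\[C@@H](O[Si](C)(C)C(C)(C)C)C/C(C)=C/CCc1ccoc1
F7 | step 12 | 4-O-(tert-butyldimethylsilyl) ether of diol 19 (primary hydroxyl free) | OC/C(CCC1OCCO1)=C\[C@@H](O[Si](C)(C)C(C)(C)C)C/C(C)=C/CCc1ccoc1
F8 | step 12 | 1-O-methanesulfonate of F7 | CS(=O)(=O)OC/C(CCC1OCCO1)=C\[C@@H](O[Si](C)(C)C(C)(C)C)C/C(C)=C/CCc1ccoc1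
F9 | step 12 | tert-butyldimethylsilyl ether of alcohol 21 | C/C(CCC1OCCO1)=C\[C@@H](O[Si](C)(C)C(C)(C)C)C/C(C)=C/CCc1ccoc1
F10 | step 19 | {(2R,3R)-3-[(3E,5S,7E)-5-acetoxy-10-(furan-3-yl)-3,7-dimethyldeca-3,7-dienyl]-2-methyloxiran-2-yl}methyl trifluoromethanesulfonate | FC(F)(F)S(=O)(=O)OC[C@@]1(C)O[C@@H]1CC/C(C)=C/[C@@H](OC(C)=O)C/C(C)=C/CCc1ccoc1
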